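**Analysis of the target**

The target 19 is a flavone: a 4H-chromen-4-one (benzo ring A fused to pyranone ring C) with a 3,4-dihydroxyphenyl ring B on C2. It is planar and has no stereocentre, so the problem is one of constitution and of the order of events. Ring A carries oxygen on C5, C7 and C8 and hydrogen only on C6; O7 bears the sulfate monoester and lies between C6–H and the free 8-OH. Three features are fragile. The aryl sulfate loses SO3 under acid. The 5,8-dihydroxy pair (a para-hydroquinone) and the ring B catechol are oxidised to quinones by air in base or by any oxidant. With a free 5-OH, ring C can open under strong acid and reclose on the other ortho oxygen (Wessely–Moser isomerisation to the 5,6,7-pattern). The difficulty is therefore to single out O7 among five phenolic oxygens, to build the 5,7,8-pattern without its 5,6,7-isomer, and to free four hydroxyls at the end without acid or oxidant. The strategy rests on ring B: it hangs on the single bond C2–C1′ and has its oxygens on the adjacent carbons C3′ and C4′. The unit C2′–C3′(O)–C4′(O)–C5′ is thus a 2,3-dioxygenated butadiene, and C1′/C6′ are the two carbons of an alkyne on C2 of the chromone. Cycloaddition and loss of two hydrogens then deliver the catechol already silylated, and all differentiation of ring A is done beforehand on a simple acetophenone.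

**Retrosynthetic reasoning**

19 back to 18 and 17: the last bonds cut are the two O–benzyl bonds at O5 and O8, and the potassium of the sulfate is exchanged for a proton. Hydrogenolysis is placed last because it frees the hydroquinone under reducing, neutral conditions; it has to spare the S–O bond and the C2=C3 bond.

17 back to 16: the two Si–O bonds on O3′ and O4′ are cut. The forward step needs a fluoride source that is neither acidic enough to touch the sulfate nor basic enough to let the catechol autoxidise.

16 back to 15: the O7–S bond. Because 15 has exactly one free hydroxyl, the sulfation has no choice to make; this is what the protecting-group pattern is there for.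

15 back to 14: the O7–allyl bond. Allyl is chosen because it is the one ether cleaved by zerovalent palladium under conditions that leave benzyl and aryl silyl ethers alone.

14 back to 13: two C–H bonds (on C2′ and C5′) are re-installed, turning the arene into a cyclohexa-1,4-diene. The forward step is a dehydrogenation that must not strip the silyl groups.

13 back to 10 and 12 (key disconnection): the bonds C1′–C2′ and C6′–C5′ are cut. This is the only cut that removes ring B as a whole and leaves a symmetric four-carbon piece, so no regiochemistry arises. It is also convergent and delivers both ring B oxygens protected. The forward reaction demands that the alkyne of 10, activated only through C2=C3–C4=O, be a competent dienophile.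

12 back to 11: both O–Si bonds; a double enol silylation of the 1,2-diketone.

10 back to 9: the alkyne C–H comes from a C–Si bond, which protects the alkyne terminus while ring C is made.

9 back to 8, then to 5 and 7: ring C is cut at O1–C2 and at C2–C3. The forward sequence is C-acylation of the acetophenone enolate by 7 and cyclodehydration of diketone 8. Because 5 has a single free phenol, the ring can close only one way, and that puts the benzyloxy group on C8.

7 back to 6: the acyl chloride comes from the acid.

5 back to 4: two O–benzyl bonds (O3 and O6 of the acetophenone). The forward step must leave O2, the oxygen that later becomes O1.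

4 back to 3 and 2: the C3–O bond of the acetophenone (future C8–O). Oxygen is introduced by Elbs oxidation, which in the symmetric 2 can attack only one kind of position.

2 back to 1: the O4–allyl bond, made first because O4 is the most acidic and only unchelated hydroxyl of 1.

**Alternatives that were turned down**

Alternative 1: Ring A is cut at C4a–C5 and traced to a 4-hydroxycyclobutenone whose carbinol carbon bears the C8a end of a 2-aryl-4-silyloxy-dihydropyran; the four ring carbons become C5–C8.
- Forward key step: heating opens the cyclobutenone (4π) to a dienylketene, the ketene carbon closes onto C4a (6π electrocyclisation), and tautomerisation gives hydroquinone A1.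
- For it: the connectivity of the four-membered ring fixes the 5,7,8-pattern beyond doubt. O7 arrives as the only tert-butyl ether and O5/O8 as free hydroxyls. On regiocontrol in ring A this alternative is stronger than the chosen route, which needs an Elbs oxidation and a selective benzylation.
- Against it: A1 is a chromane at the flavan-4-ol level with two stereocentres (C2, C4) that the target lacks. The cis relation is made only to be destroyed. C4 must be desilylated and oxidised and C2–C3 dehydrogenated in the presence of a hydroquinone, or of its protected form at the cost of further steps. The tert-butyl ether and the diphenylmethylene ketal are both acid-labile, so freeing O7 alone needs more protecting-group traffic. The metallated dihydropyran is itself a multistep object.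
- Comparison: the chosen strategy reaches the flavone at its final oxidation level, makes no stereocentre and uses only classical steps before the key step. It pays with less certain regiocontrol in ring A.

Alternative 2: Ring A is cut at C5–C6 and built on a preformed 4-pyranone (ring C) that carries the aryl group, an ester on the future C4a and a 1-benzyloxy-2-oxopropyl chain on the future C8a.
- Forward key step: the methyl ketone enolate attacks the ester (6-exo-trig Claisen closure) and enolisation aromatises ring A to A2.
- For it: A2 has O8 and the ring B oxygens as benzyl ethers and O5/O7 free. The chelated 5-OH is inert, so O7 can be sulfated directly and one hydrogenolysis finishes the synthesis. Those two steps after the key step compare with five in the chosen route; on end-game economy this alternative is clearly stronger.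
- Against it: the pyranone precursor is densely functionalised and its own assembly is long and without close analogy. The most acidic C–H is the benzyloxy-bearing methine (future C8), not the methyl group, so the closure must proceed through the minor enolate. 3-Acyl-4-pyranones are opened by bases and nucleophiles at C2/C6. The mono-sulfation relies on chelation rather than on protection.
- Comparison: the chosen strategy offers a precursor reached in few classical steps and concentrates the uncertainty in one well-defined reactivity question.

Alternative 3: Ring C is cut at O1–C8a; the precursor is a 2-acylhydroquinone whose acyl group is a 1,3-diketone carrying the benzyl-protected ring B.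
- Forward key step: anodic oxidation gives the acylquinone, the diketone enol oxygen adds to the quinone carbon next to the acyl group (6-endo-trig oxa-Michael), and tautomerisation gives A3.
- For it: the new C–O bond can form at one position only, so the 5,7,8-pattern is secure. Ring B is introduced by ordinary acylation and no chemical oxidant is needed. The end game (benzylation of O5/O8, deallylation, sulfation, one global hydrogenolysis) is one step shorter than the chosen one. On regiochemical security and end-game length this alternative is as strong or stronger.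
- Against it: A3 is a free hydroquinone that is richer in electrons than its precursor, so over-oxidation at the anode to the corresponding quinone has to be held back. The alkoxy-substituted quinone intermediate offers a second electrophilic site. The chelated 5-OH and the air-sensitive hydroquinone must then be benzylated under base.
- Comparison: the chosen strategy keeps O5 and O8 masked from the acetophenone stage to the final step, so no intermediate is a free hydroquinone. It also builds ring B convergently in one bond-forming event.

Key step: step 8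

Assumption: the target is taken as the free hydrogen sulfate as drawn; the sulfate is carried as its potassium salt and protonated only in the last operation, since aryl hydrogen sulfates lose SO3 under their own acidity.

**Route**

Step 1
Reactants: 1 2,4,6-trihydroxyacetophenone
Product: 2 1-[4-(allyloxy)-2,6-dihydroxyphenyl]ethan-1-one
Conditions: allyl bromide (1.05 equiv), K2CO3 (1.1 equiv), acetone, 40 °C
Reagents that add atoms: allyl bromide, C=CCBr
Why: Williamson etherification; O4 is para to the acetyl group and not hydrogen-bonded to it, so it is the most acidic hydroxyl and should be alkylated first, while the two ortho hydroxyls stay in the chelate.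

Step 2
Reactants: 2 1-[4-(allyloxy)-2,6-dihydroxyphenyl]ethan-1-one
Product: 4 1-[4-(allyloxy)-2,3,6-trihydroxyphenyl]ethan-1-one, via potassium aryl sulfate 3 (not isolated)
Conditions: K2S2O8 (1.1 equiv), aq. KOH, 0 → 20 °C, N2; then aq. HCl, Na2SO3, 85 °C
Reagents that add atoms: potassium peroxodisulfate, [K+].[K+].[O-]S(=O)(=O)OOS(=O)(=O)[O-]
Why: Elbs persulfate oxidation; the phenoxide attacks a peroxide oxygen through its para carbon, and in symmetric 2 both free ring positions are equivalent (para to one phenoxide, ortho to the other), so a single aryl sulfate 3 should form. The sulfate shields the new oxygen from further oxidation until acid hydrolysis releases triol 4; the aryl allyl ether tolerates cold alkali and brief hot dilute acid.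

Step 3
Reactants: 4 1-[4-(allyloxy)-2,3,6-trihydroxyphenyl]ethan-1-one
Product: 5 1-[4-(allyloxy)-3,6-bis(benzyloxy)-2-hydroxyphenyl]ethan-1-one
Conditions: BnBr (2.1 equiv), K2CO3 (2.2 equiv), acetone, 50 °C, Ar
Reagents that add atoms: benzyl bromide, BrCc1ccccc1
Why: Williamson etherification under chelation control; O3 is not hydrogen-bonded and O6 has only hydrogen as its second neighbour, so both should be alkylated, whereas O2, wedged between the acetyl group and the new O3 ether, keeps the hydrogen bond to the carbonyl and stays free. Argon protects the hydroquinone-type triol from air.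

Step 4
Reactants: 6 3-(trimethylsilyl)prop-2-ynoic acid
Product: 7 3-(trimethylsilyl)prop-2-ynoyl chloride
Conditions: (COCl)2 (1.2 equiv), DMF (cat.), CH2Cl2, 0 °C → rt; used crude
Reagents that add atoms: oxalyl chloride, O=C(Cl)C(=O)Cl
Why: Standard acid chloride formation through the chloroiminium species from DMF and oxalyl chloride; the silylalkyne is inert and all by-products are gases.

Step 5
Reactants: 5 1-[4-(allyloxy)-3,6-bis(benzyloxy)-2-hydroxyphenyl]ethan-1-one; 7 3-(trimethylsilyl)prop-2-ynoyl chloride
Product: 9 7-(allyloxy)-5,8-bis(benzyloxy)-2-[(trimethylsilyl)ethynyl]-4H-chromen-4-one, via alkynyl 1,3-diketone 8 (not isolated)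
Conditions: LiN(SiMe3)2 (3.1 equiv), THF, −78 °C; 7, −78 → −10 °C; AcOH; then p-TsOH·H2O (10 mol%), toluene, 60 °C
Reagents that add atoms: none
Why: Baker–Venkataraman-type chromone synthesis; the lithium phenoxide-enolate is acylated at the carbonyl carbon of 7 (any O-acylation converges by acyl transfer) and the third equivalent of base stores diketone 8 as its enolate. Under acid the only free phenol (O2) adds to the ynone carbonyl (6-exo-trig) and loss of water gives the pyranone; the trimethylsilyl group blocks the alkyne terminus against conjugate addition.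

Step 6
Reactants: 9 7-(allyloxy)-5,8-bis(benzyloxy)-2-[(trimethylsilyl)ethynyl]-4H-chromen-4-one
Product: 10 7-(allyloxy)-5,8-bis(benzyloxy)-2-ethynyl-4H-chromen-4-one
Conditions: Bu4NF (1.1 equiv), AcOH (1.2 equiv), THF, −20 → 0 °C
Reagents that add atoms: none
Why: Fluoride-induced protodesilylation of an alkynylsilane; the acetic acid buffer keeps basic species from adding to the electrophilic terminal ynenone, and the ethers are untouched.

Step 7
Reactants: 11 butane-2,3-dione
Product: 12 2,3-bis[(tert-butyldimethylsilyl)oxy]buta-1,3-diene
Conditions: t-BuMe2SiOTf (2.2 equiv), Et3N (3 equiv), CH2Cl2, 0 °C → rt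
Reagents that add atoms: tert-butyldimethylsilyl trifluoromethanesulfonate, CC(C)(C)[Si](C)(C)OS(=O)(=O)C(F)(F)F
Why: Double soft enolisation and O-silylation of a 1,2-diketone with a silyl triflate and a tertiary amine, the usual access to 2,3-bis(silyloxy)butadienes; the bulky silyl group is chosen so that the later aryl silyl ethers survive oxidant, amine and pyridine.

Step 8
Reactants: 10 7-(allyloxy)-5,8-bis(benzyloxy)-2-ethynyl-4H-chromen-4-one; 12 2,3-bis[(tert-butyldimethylsilyl)oxy]buta-1,3-diene
Product: 13 7-(allyloxy)-5,8-bis(benzyloxy)-2-{4,5-bis[(tert-butyldimethylsilyl)oxy]cyclohexa-1,4-dien-1-yl}-4H-chromen-4-one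
Conditions: 12 (3 equiv), BHT (5 mol%), toluene (1 M), 120 °C, sealed base-washed tube; filtration through Et3N-deactivated SiO2
Reagents that add atoms: none
Why: Proposed new method: a thermal normal-demand Diels–Alder reaction in which the electron-rich diene 12 (HOMO raised by two silyloxy groups) adds across the terminal alkyne of 10, whose LUMO is lowered because the triple bond ends the conjugated chain C≡C–C2=C3–C4=O; both σ bonds, C1′–C2′ and C6′–C5′ in flavone numbering, form suprafacially in one concerted (4+2) step. The closest known reaction type is the cycloaddition of 2,3-bis(silyloxy)butadienes to alkynes bearing the carbonyl acceptor directly (alkynoates, ynones), followed by dehydrogenation to catechol ethers; here the acceptor acts through one more double bond, which is why the step counts as new and is run hot, concentrated and with excess diene. Ring B is closed by this intermolecular cycloaddition as a cyclohexa-1,4-diene, four carbons from 12 and two from the alkyne. No stereocentre is formed. Regiochemistry cannot arise because 12 is symmetric about its central bond, so either orientation places the two silyloxy carbons meta and para to the chromone. Chemoselectivity is needed between the alkyne and the two alkenes of 10: C2=C3 is trisubstituted and carries the donor O1, and the allyl double bond is unactivated, so the unhindered terminal alkyne should be the only dienophile. The temperature stays at 120 °C, below the range in which the O7 allyl ether would undergo aromatic Claisen rearrangement to C6, and BHT suppresses radical polymerisation of the diene.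

Step 9
Reactants: 13 7-(allyloxy)-5,8-bis(benzyloxy)-2-{4,5-bis[(tert-butyldimethylsilyl)oxy]cyclohexa-1,4-dien-1-yl}-4H-chromen-4-one
Product: 14 7-(allyloxy)-5,8-bis(benzyloxy)-2-{3,4-bis[(tert-butyldimethylsilyl)oxy]phenyl}-4H-chromen-4-one
Conditions: DDQ (1.1 equiv), toluene, 0 °C → rt
Reagents that add atoms: none
Why: Quinone dehydrogenation of a cyclohexa-1,4-diene; hydride abstraction from a doubly allylic CH2 gives a silyloxy-stabilised cyclohexadienyl cation that aromatises by proton loss. Benzyl and allyl ethers are inert to DDQ at room temperature, and O5/O8 are still protected, so no hydroquinone is exposed to the oxidant.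

Step 10
Reactants: 14 7-(allyloxy)-5,8-bis(benzyloxy)-2-{3,4-bis[(tert-butyldimethylsilyl)oxy]phenyl}-4H-chromen-4-one
Product: 15 5,8-bis(benzyloxy)-2-{3,4-bis[(tert-butyldimethylsilyl)oxy]phenyl}-7-hydroxy-4H-chromen-4-one
Conditions: Pd(PPh3)4 (5 mol%), morpholine (3 equiv), THF, rt
Reagents that add atoms: none
Why: Tsuji–Trost-type deallylation; zerovalent palladium ionises the aryl allyl ether (the chromone 7-oxide is a good leaving group) to a π-allylpalladium species that morpholine intercepts. Benzyl and aryl silyl ethers do not react.

Step 11
Reactants: 15 5,8-bis(benzyloxy)-2-{3,4-bis[(tert-butyldimethylsilyl)oxy]phenyl}-7-hydroxy-4H-chromen-4-one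
Product: 16 potassium 5,8-bis(benzyloxy)-2-{3,4-bis[(tert-butyldimethylsilyl)oxy]phenyl}-4-oxo-4H-chromen-7-yl sulfate
Conditions: SO3·pyridine (4 equiv), pyridine, 40 °C; then aq. KHCO3, 0 °C
Reagents that add atoms: sulfur trioxide–pyridine complex, [O-]S(=O)(=O)[n+]1ccccc1; potassium hydrogen carbonate, [K+].OC([O-])=O
Why: O-Sulfation of a phenol with an amine–SO3 complex; 15 has one free hydroxyl, so only O7 can react. The bicarbonate work-up fixes the product as the base-stable potassium salt without any acid contact.

Step 12
Reactants: 16 potassium 5,8-bis(benzyloxy)-2-{3,4-bis[(tert-butyldimethylsilyl)oxy]phenyl}-4-oxo-4H-chromen-7-yl sulfate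
Product: 17 potassium 5,8-bis(benzyloxy)-2-(3,4-dihydroxyphenyl)-4-oxo-4H-chromen-7-yl sulfate
Conditions: KHF2 (3 equiv), MeOH–THF, rt
Reagents that add atoms: none
Why: Fluoride cleavage of aryl silyl ethers; bifluoride in methanol is selective for phenolic silyl ethers, does not attack a sulfate monoanion and keeps the cation uniform. The medium is not basic, so the catechol should not autoxidise.

Step 13
Reactants: 17 potassium 5,8-bis(benzyloxy)-2-(3,4-dihydroxyphenyl)-4-oxo-4H-chromen-7-yl sulfate
Product: 19 8-hydroxyluteolin 7-sulfate [2-(3,4-dihydroxyphenyl)-5,8-dihydroxy-4-oxo-4H-chromen-7-yl hydrogen sulfate], via potassium salt 18 (not isolated)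
Conditions: H2 (1 atm), Pd/C (10% Pd), degassed MeOH–THF, rt; filtration under Ar; then sulfonic acid resin (H+ form), MeOH–H2O, 0 °C; freeze-drying
Reagents that add atoms: none
Why: Hydrogenolysis of aryl benzyl ethers over palladium; the aryl sulfate and the vinylogous-ester C2=C3 bond are expected to survive 1 atm of hydrogen, and the hydroquinone and catechol appear under reducing conditions. Cold proton exchange on the resin then converts salt 18 into 19, which is freeze-dried at once to limit acid-induced loss of SO3.

**Compound list**

1 | 1-(2,4,6-trihydroxyphenyl)ethan-1-one (2,4,6-trihydroxyacetophenone) | CC(=O)c1c(O)cc(O)cc1O | starting material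
2 | 1-[4-(allyloxy)-2,6-dihydroxyphenyl]ethan-1-one | CC(=O)c1c(O)cc(OCC=C)cc1O | intermediate
3 | potassium 3-acetyl-6-(allyloxy)-2,4-dihydroxyphenyl sulfate | [K+].CC(=O)c1c(O)c(OS(=O)(=O)[O-])c(OCC=C)cc1O | intermediate
4 | 1-[4-(allyloxy)-2,3,6-trihydroxyphenyl]ethan-1-one | CC(=O)c1c(O)c(O)c(OCC=C)cc1O | intermediate
5 | 1-[4-(allyloxy)-3,6-bis(benzyloxy)-2-hydroxyphenyl]ethan-1-one | CC(=O)c1c(O)c(OCc2ccccc2)c(OCC=C)cc1OCc1ccccc1 | intermediate
6 | 3-(trimethylsilyl)prop-2-ynoic acid | C[Si](C)(C)C#CC(=O)O | starting material
7 | 3-(trimethylsilyl)prop-2-ynoyl chloride | C[Si](C)(C)C#CC(=O)Cl | intermediate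
8 | 1-[4-(allyloxy)-3,6-bis(benzyloxy)-2-hydroxyphenyl]-5-(trimethylsilyl)pent-4-yne-1,3-dione | C[Si](C)(C)C#CC(=O)CC(=O)c1c(O)c(OCc2ccccc2)c(OCC=C)cc1OCc1ccccc1 | intermediate
9 | 7-(allyloxy)-5,8-bis(benzyloxy)-2-[(trimethylsilyl)ethynyl]-4H-chromen-4-one | C[Si](C)(C)C#Cc1cc(=O)c2c(OCc3ccccc3)cc(OCC=C)c(OCc3ccccc3)c2o1 | intermediate
10 | 7-(allyloxy)-5,8-bis(benzyloxy)-2-ethynyl-4H-chromen-4-one | C#Cc1cc(=O)c2c(OCc3ccccc3)cc(OCC=C)c(OCc3ccccc3)c2o1 | intermediate
11 | butane-2,3-dione | CC(=O)C(C)=O | starting material
12 | 2,3-bis[(tert-butyldimethylsilyl)oxy]buta-1,3-diene | C=C(O[Si](C)(C)C(C)(C)C)C(=C)O[Si](C)(C)C(C)(C)C | intermediate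
13 | 7-(allyloxy)-5,8-bis(benzyloxy)-2-{4,5-bis[(tert-butyldimethylsilyl)oxy]cyclohexa-1,4-dien-1-yl}-4H-chromen-4-one | O=c1cc(C2=CCC(O[Si](C)(C)C(C)(C)C)=C(O[Si](C)(C)C(C)(C)C)C2)oc2c(OCc3ccccc3)c(OCC=C)cc(OCc3ccccc3)c12 | intermediate
14 | 7-(allyloxy)-5,8-bis(benzyloxy)-2-{3,4-bis[(tert-butyldimethylsilyl)oxy]phenyl}-4H-chromen-4-one | O=c1cc(-c2ccc(O[Si](C)(C)C(C)(C)C)c(O[Si](C)(C)C(C)(C)C)c2)oc2c(OCc3ccccc3)c(OCC=C)cc(OCc3ccccc3)c12 | intermediate
15 | 5,8-bis(benzyloxy)-2-{3,4-bis[(tert-butyldimethylsilyl)oxy]phenyl}-7-hydroxy-4H-chromen-4-one | O=c1cc(-c2ccc(O[Si](C)(C)C(C)(C)C)c(O[Si](C)(C)C(C)(C)C)c2)oc2c(OCc3ccccc3)c(O)cc(OCc3ccccc3)c12 | intermediate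
16 | potassium 5,8-bis(benzyloxy)-2-{3,4-bis[(tert-butyldimethylsilyl)oxy]phenyl}-4-oxo-4H-chromen-7-yl sulfate | [K+].O=c1cc(-c2ccc(O[Si](C)(C)C(C)(C)C)c(O[Si](C)(C)C(C)(C)C)c2)oc2c(OCc3ccccc3)c(OS(=O)(=O)[O-])cc(OCc3ccccc3)c12 | intermediate
17 | potassium 5,8-bis(benzyloxy)-2-(3,4-dihydroxyphenyl)-4-oxo-4H-chromen-7-yl sulfate | [K+].O=c1cc(-c2ccc(O)c(O)c2)oc2c(OCc3ccccc3)c(OS(=O)(=O)[O-])cc(OCc3ccccc3)c12 | intermediate
18 | potassium 2-(3,4-dihydroxyphenyl)-5,8-dihydroxy-4-oxo-4H-chromen-7-yl sulfate | [K+].O=c1cc(-c2ccc(O)c(O)c2)oc2c(O)c(OS(=O)(=O)[O-])cc(O)c12 | intermediate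
19 | 8-hydroxyluteolin 7-sulfate: 2-(3,4-dihydroxyphenyl)-5,8-dihydroxy-4-oxo-4H-chromen-7-yl hydrogen sulfate | O=c1cc(-c2ccc(O)c(O)c2)oc2c(O)c(OS(=O)(=O)O)cc(O)c12 | target

**Step count and risk**

Total: 13 steps. Longest linear sequence: 11 steps (1 to 19 through steps 1, 2, 3, 5, 6, 8, 9, 10, 11, 12 and 13); steps 4 and 7 are one-step side branches.

Step 8 (key step, the one step without direct precedent on this substrate class). Most likely failure: the cycloaddition does not turn over, because the alkyne is activated only through the C2=C3 relay and its barrier may lie above what the other groups tolerate. Forcing the temperature would bring desilylation or oligomerisation of 12 and Claisen migration of the allyl group to C6. The fallback uses established chemistry, keeps the cycloaddition construction of ring B but runs it on a classical dienophile, and closes ring C afterwards. It sets out from 12 and 5 and rejoins the route at 14; steps 4 to 6 are then not needed. Diene 12 is heated with ethyl propiolate (toluene, 110 °C) to give ethyl 4,5-bis[(tert-butyldimethylsilyl)oxy]cyclohexa-1,4-diene-1-carboxylate F1. DDQ then gives ethyl 3,4-bis[(tert-butyldimethylsilyl)oxy]benzoate F2. The lithium dianion of 5 (LiN(SiMe3)2, THF, −78 °C → rt) undergoes Claisen condensation with F2 to 1-[4-(allyloxy)-3,6-bis(benzyloxy)-2-hydroxyphenyl]-3-{3,4-bis[(tert-butyldimethylsilyl)oxy]phenyl}propane-1,3-dione F3. Cyclodehydration with catalytic p-TsOH in toluene at 60 °C should give 14.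

Step 5. Most likely failure: diversion of the alkynyl diketone, either by conjugate addition of the enolate to the acylating agent or by 6-endo closure of the diketone enol oxygen onto the ynone (to a 4-pyranone) in place of hemiketal formation and dehydration. The fallback builds the chromone first and the alkyne afterwards; it sets out from 5 and rejoins at 10, bypassing 7, 8 and 9. Condensation of 5 with diethyl oxalate (NaOEt, EtOH) and acid-catalysed ring closure (cat. H2SO4, EtOH) gives ethyl 7-(allyloxy)-5,8-bis(benzyloxy)-4-oxo-4H-chromene-2-carboxylate F4. NaBH4 (MeOH–THF, 0 °C) reduces the activated ester to 7-(allyloxy)-5,8-bis(benzyloxy)-2-(hydroxymethyl)-4H-chromen-4-one F5. MnO2 in CH2Cl2 gives 7-(allyloxy)-5,8-bis(benzyloxy)-4-oxo-4H-chromene-2-carbaldehyde F6. Colvin homologation with lithiated (trimethylsilyl)diazomethane (Me3SiCHN2, LiN(iPr)2, THF, −78 → 0 °C), which needs no alcoholic base, should give 10.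

Step 3. Most likely failure: benzylation at the wrong ortho oxygen (O2 in place of O6), or of all three hydroxyls. The first error would pass through ring closure into the 5,6,7-oxygenated series. The fallback fixes the position of the new oxygen by construction; it sets out from 2 and rejoins at 5, and it also makes step 2 unnecessary. Monobenzylation of 2 (BnBr 1.0 equiv, K2CO3, acetone) gives 1-[4-(allyloxy)-2-(benzyloxy)-6-hydroxyphenyl]ethan-1-one F7. Magnesium-directed ortho-formylation (MgCl2, Et3N, paraformaldehyde, MeCN, reflux) next to the only free hydroxyl gives 3-acetyl-6-(allyloxy)-4-(benzyloxy)-2-hydroxybenzaldehyde F8. Dakin oxidation (H2O2, aq. NaOH, 0 °C) gives 1-[4-(allyloxy)-6-(benzyloxy)-2,3-dihydroxyphenyl]ethan-1-one F9. Benzylation of its unchelated hydroxyl (BnBr 1.0 equiv, K2CO3, acetone) gives 5.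

Step 2. Most likely failure: oxidative degradation of the electron-rich ring and low conversion, as is common in persulfate oxidations of polyphenols, together with radical attack on the allyl group if the persulfate decomposes homolytically. The fallback replaces the direct oxidation by formylation and oxidative deformylation; it sets out from 2 and rejoins at 4. Magnesium-directed formylation of symmetric 2 (MgCl2, Et3N, paraformaldehyde, MeCN, reflux) gives 3-acetyl-6-(allyloxy)-2,4-dihydroxybenzaldehyde F10. Dakin oxidation (H2O2 1 equiv, aq. NaOH, 0 °C), faster at the aldehyde than at the acetyl group, gives 4.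

Step 12. Most likely failure: partial hydrolytic loss of the sulfate in the weakly acidic bifluoride medium, or incomplete cleavage of the second silyl ether, leaving a polar salt that is hard to purify. The fallback removes the silyl groups before the sulfate exists and carries all four remaining oxygens as benzyl ethers, so that one hydrogenolysis ends the synthesis. It sets out from 14 and rejoins at 18.
- Buffered fluoride (Bu4NF, AcOH, THF, 0 °C) gives 7-(allyloxy)-5,8-bis(benzyloxy)-2-(3,4-dihydroxyphenyl)-4H-chromen-4-one F11.
- BnBr and K2CO3 in DMF give 7-(allyloxy)-5,8-bis(benzyloxy)-2-[3,4-bis(benzyloxy)phenyl]-4H-chromen-4-one F12.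
- Pd(PPh3)4 and morpholine give 5,8-bis(benzyloxy)-2-[3,4-bis(benzyloxy)phenyl]-7-hydroxy-4H-chromen-4-one F13.
- SO3·pyridine followed by aq. KHCO3 gives potassium 5,8-bis(benzyloxy)-2-[3,4-bis(benzyloxy)phenyl]-4-oxo-4H-chromen-7-yl sulfate F14.
- Hydrogenolysis (H2, Pd/C) gives 18.

**Further compounds**

F1 | step 8 | ethyl 4,5-bis[(tert-butyldimethylsilyl)oxy]cyclohexa-1,4-diene-1-carboxylate | CCOC(=O)C1=CCC(O[Si](C)(C)C(C)(C)C)=C(O[Si](C)(C)C(C)(C)C)C1
F2 | step 8 | ethyl 3,4-bis[(tert-butyldimethylsilyl)oxy]benzoate | CCOC(=O)c1ccc(O[Si](C)(C)C(C)(C)C)c(O[Si](C)(C)C(C)(C)C)c1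
F3 | step 8 | 1-[4-(allyloxy)-3,6-bis(benzyloxy)-2-hydroxyphenyl]-3-{3,4-bis[(tert-butyldimethylsilyl)oxy]phenyl}propane-1,3-dione | O=C(CC(=O)c1ccc(O[Si](C)(C)C(C)(C)C)c(O[Si](C)(C)C(C)(C)C)c1)c1c(O)c(OCc2ccccc2)c(OCC=C)cc1OCc1ccccc1
F4 | step 5 | ethyl 7-(allyloxy)-5,8-bis(benzyloxy)-4-oxo-4H-chromene-2-carboxylate | CCOC(=O)c1cc(=O)c2c(OCc3ccccc3)cc(OCC=C)c(OCc3ccccc3)c2o1
F5 | step 5 | 7-(allyloxy)-5,8-bis(benzyloxy)-2-(hydroxymethyl)-4H-chromen-4-one | OCc1cc(=O)c2c(OCc3ccccc3)cc(OCC=C)c(OCc3ccccc3)c2o1
F6 | step 5 | 7-(allyloxy)-5,8-bis(benzyloxy)-4-oxo-4H-chromene-2-carbaldehyde | O=Cc1cc(=O)c2c(OCc3ccccc3)cc(OCC=C)c(OCc3ccccc3)c2o1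
F7 | step 3 | 1-[4-(allyloxy)-2-(benzyloxy)-6-hydroxyphenyl]ethan-1-one | CC(=O)c1c(O)cc(OCC=C)cc1OCc1ccccc1
F8 | step 3 | 3-acetyl-6-(allyloxy)-4-(benzyloxy)-2-hydroxybenzaldehyde | CC(=O)c1c(O)c(C=O)c(OCC=C)cc1OCc1ccccc1
F9 | step 3 | 1-[4-(allyloxy)-6-(benzyloxy)-2,3-dihydroxyphenyl]ethan-1-one | CC(=O)c1c(O)c(O)c(OCC=C)cc1OCc1ccccc1
F10 | step 2 | 3-acetyl-6-(allyloxy)-2,4-dihydroxybenzaldehyde | CC(=O)c1c(O)cc(OCC=C)c(C=O)c1O
F11 | step 12 | 7-(allyloxy)-5,8-bis(benzyloxy)-2-(3,4-dihydroxyphenyl)-4H-chromen-4-one | O=c1cc(-c2ccc(O)c(O)c2)oc2c(OCc3ccccc3)c(OCC=C)cc(OCc3ccccc3)c12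
F12 | step 12 | 7-(allyloxy)-5,8-bis(benzyloxy)-2-[3,4-bis(benzyloxy)phenyl]-4H-chromen-4-one | O=c1cc(-c2ccc(OCc3ccccc3)c(OCc3ccccc3)c2)oc2c(OCc3ccccc3)c(OCC=C)cc(OCc3ccccc3)c12
F13 | step 12 | 5,8-bis(benzyloxy)-2-[3,4-bis(benzyloxy)phenyl]-7-hydroxy-4H-chromen-4-one | O=c1cc(-c2ccc(OCc3ccccc3)c(OCc3ccccc3)c2)oc2c(OCc3ccccc3)c(O)cc(OCc3ccccc3)c12
F14 | step 12 | potassium 5,8-bis(benzyloxy)-2-[3,4-bis(benzyloxy)phenyl]-4-oxo-4H-chromen-7-yl sulfate | [K+].O=c1cc(-c2ccc(OCc3ccccc3)c(OCc3ccccc3)c2)oc2c(OCc3ccccc3)c(OS(=O)(=O)[O-])cc(OCc3ccccc3)c12
A1 | alternative 1 | cis-7-tert-butoxy-4-[(tert-butyldimethylsilyl)oxy]-2-(2,2-diphenyl-1,3-benzodioxol-5-yl)chromane-5,8-diol (racemic, 2R,4R enantiomer drawn) | CC(C)(C)Oc1cc(O)c2c(c1O)O[C@@H](c1ccc3OC(c4ccccc4)(c4ccccc4)Oc3c1)C[C@H]2O[Si](C)(C)C(C)(C)C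
A2 | alternative 2 | 8-(benzyloxy)-2-[3,4-bis(benzyloxy)phenyl]-5,7-dihydroxy-4H-chromen-4-one | O=c1cc(-c2ccc(OCc3ccccc3)c(OCc3ccccc3)c2)oc2c(OCc3ccccc3)c(O)cc(O)c12
A3 | alternative 3 | 7-(allyloxy)-2-[3,4-bis(benzyloxy)phenyl]-5,8-dihydroxy-4H-chromen-4-one | O=c1cc(-c2ccc(OCc3ccccc3)c(OCc3ccccc3)c2)oc2c(O)c(OCC=C)cc(O)c12
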